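**Plan**
Cuts: C6–OMe and the ring bond O1–C6 (peroxyketal → (Z)-γ-hydroperoxy enone → its E isomer), then C4=C5 (Wittig), then C3–O2 (O2 onto an aldehyde enamine). The ylide is cut at C5–C6 (acylation).
Forward: heptadecanoyl chloride gives the C5–C22 keto ylide, and methyl 4-oxobutanoate (C1–C4) gives a (3S)-α-peroxy aldehyde. A Wittig reaction joins them, and the only ring, the 3,6-dihydro-1,2-dioxin O1–O2–C3–C4=C5–C6, is closed last.
Enabling feature: C6 is a peroxyketal carbon flanked by O1, OMe and the C4=C5 alkene. It is a masked enone carbonyl whose two C–O bonds form and break reversibly through an allyl-conjugated peroxycarbenium ion. C3–O2 is configurationally inert, and the ring alkene is the one enone geometry from which the C3–OOH group can reach C6.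
Stereochemistry: C3 (S) comes from catalyst-controlled attack of singlet oxygen on a chiral enamine. C6 (S) is relayed from C3 in a stereoconvergent key step (light-driven E/Z pumping, ring–chain and ketal equilibria) that funnels alkene isomers and C6 epimers into the anomerically favoured isomer with OMe and CH2CO2Me cis.

Key step: step 4

Remark: atom numbers follow the docosanoate chain and coincide with the ring locants (C1 ester carbonyl, C3 ring CH bound to O2, C6 ketal carbon bound to O1, C7–C22 hexadecyl). The SMILES corresponds to (3S,6S), with OMe and CH2CO2Me on the same ring face.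

Step 1
Reactants: 1 methyltriphenylphosphonium bromide; 2 heptadecanoyl chloride
Product: 4 1-(triphenyl-λ5-phosphanylidene)octadecan-2-one, via methylenetriphenylphosphorane 3 (not isolated)
Conditions: 1 (2 equiv), n-BuLi (2 equiv), THF, 0 °C; then 2 (1 equiv), −78 °C → rt; recrystallised free of Ph3P
Reagents that add atoms: none
Why: Acylation of the non-stabilised ylide 3 by the acid chloride followed by transylidation (a second equivalent of 3 deprotonates the acylphosphonium salt) is the standard entry to keto-stabilised Wittig reagents, and no stereocentre is involved.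

Step 2
Reactants: 5 methyl 4-oxobutanoate
Product: 7 methyl (3S)-3-[(2-methoxypropan-2-yl)peroxy]-4-oxobutanoate, via alpha-hydroperoxy aldehyde 6 (not isolated)
Conditions: (S)-α,α-diphenylprolinol TMS ether (20 mol %), tetraphenylporphyrin (1 mol %), O2, white LED, CH2Cl2, −20 °C; then 2-methoxypropene, PPTS (30 mol %), 0 °C
Reagents that add atoms: dioxygen O=O; 2-methoxypropene C=C(C)OC
Why: This is the enamine-catalysed asymmetric α-oxygenation of an aldehyde with singlet oxygen: in the anti (E)-enamine of 5 the CPh2(OSiMe3) group blocks one face, so 1O2 should bond to C3 from the open face and set (3S) (the sense shown by other electrophiles with this catalyst), hydrolysis of the iminium ion releases 6, and acid-catalysed addition of its OOH group to 2-methoxypropene (perketal protection) stops peroxyhemiacetal and dioxetane-type decay and makes the aldehyde isolable.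

Step 3
Reactants: 7 methyl (3S)-3-[(2-methoxypropan-2-yl)peroxy]-4-oxobutanoate; 4 1-(triphenyl-λ5-phosphanylidene)octadecan-2-one
Product: 8 methyl (3S,4E)-3-[(2-methoxypropan-2-yl)peroxy]-6-oxodocos-4-enoate
Conditions: CH2Cl2, rt, dark
Reagents that add atoms: none
Why: Wittig olefination with a keto-stabilised ylide is E-selective and runs under neutral, salt-free conditions that perketal-protected α-peroxy aldehydes tolerate, so the C4=C5 bond is made without touching the O–O bond or epimerising C3.

Step 4
Reactants: 8 methyl (3S,4E)-3-[(2-methoxypropan-2-yl)peroxy]-6-oxodocos-4-enoate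
Product: 12 6-epi-chondrillin = methyl 2-[(3S,6S)-6-hexadecyl-6-methoxy-3,6-dihydro-1,2-dioxin-3-yl]acetate, via free E-hydroperoxide 9 (not isolated), via Z-enone 10 (not isolated), via dioxinol 11 (not isolated)
Conditions: p-TsOH·H2O (10 mol %), MeOH/CH2Cl2, Ar, hν (350–365 nm, Pyrex), 0–10 °C; then dark, rt, until the C6 epimers have equilibrated
Reagents that add atoms: methanol CO
Why: The acid first cleaves the 2-methoxyprop-2-yl perketal to give 9, and n→π* excitation then interconverts 9 and its Z isomer 10; only in 10 can the terminal oxygen of the C3–OOH group reach C6, so 10 is drained by 6-exo-trig addition to the C6 carbonyl (O1–C6 bond) as dioxinol 11, which has lost the enone chromophore and cannot be pumped back. Acid then ionises 11 to the ring peroxycarbenium ion (O1=C6+, conjugated with C4=C5), which methanol captures reversibly to give the peroxyketal. The closest known reaction types are the photoisomerisation–cyclisation of γ-hydroperoxy enones to 3,6-dihydro-1,2-dioxin-3-ols and the acid-catalysed alcohol exchange of peroxyketals, here run in one flask. C3 is a spectator (its C3–O2 and C3–H bonds are never broken) and controls the only new stereocentre, C6: in the half-chair only the (6S) epimer can place OMe pseudoaxial (anomeric nO1→σ*C6–OMe overlap) while the hexadecyl chain and the C3 side chain both stay pseudoequatorial, and pseudoaxial attack on the cation with the C3 substituent pseudoequatorial leads to the same epimer. Because every event after the photochemical one is reversible under the acid, the E/Z mixture, both epimers of 11 and any (6R) ketal should converge on (3S,6S)-12. The step needs isomerisation to outrun γ-hydrogen abstraction and O–O homolysis, which the substrate secures by having the enone as its only chromophore above 330 nm and by holding the OOH group of 10 within bonding distance of C6, so that acid-catalysed trapping is fast.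

**Compound list**
1 | methyltriphenylphosphonium bromide | C[P+](c1ccccc1)(c1ccccc1)c1ccccc1.[Br-] | starting material
2 | heptadecanoyl chloride | CCCCCCCCCCCCCCCCC(=O)Cl | starting material
3 | methylenetriphenylphosphorane | C=P(c1ccccc1)(c1ccccc1)c1ccccc1 | intermediate
4 | 1-(triphenyl-λ5-phosphanylidene)octadecan-2-one | CCCCCCCCCCCCCCCCC(=O)C=P(c1ccccc1)(c1ccccc1)c1ccccc1 | intermediate
5 | methyl 4-oxobutanoate | COC(=O)CCC=O | starting material
6 | methyl (3S)-3-hydroperoxy-4-oxobutanoate | O=C[C@H](CC(=O)OC)OO | intermediate
7 | methyl (3S)-3-[(2-methoxypropan-2-yl)peroxy]-4-oxobutanoate | O=C[C@H](CC(=O)OC)OOC(C)(C)OC | intermediate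
8 | methyl (3S,4E)-3-[(2-methoxypropan-2-yl)peroxy]-6-oxodocos-4-enoate | CCCCCCCCCCCCCCCCC(=O)/C=C/[C@H](CC(=O)OC)OOC(C)(C)OC | intermediate
9 | methyl (3S,4E)-3-hydroperoxy-6-oxodocos-4-enoate | CCCCCCCCCCCCCCCCC(=O)/C=C/[C@H](CC(=O)OC)OO | intermediate
10 | methyl (3S,4Z)-3-hydroperoxy-6-oxodocos-4-enoate | CCCCCCCCCCCCCCCCC(=O)/C=C\[C@H](CC(=O)OC)OO | intermediate
11 | methyl 2-[(3S)-6-hexadecyl-6-hydroxy-3,6-dihydro-1,2-dioxin-3-yl]acetate (C6 epimers in ring–chain equilibrium) | CCCCCCCCCCCCCCCCC1(O)C=C[C@H](CC(=O)OC)OO1 | intermediate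
12 | 6-epi-chondrillin, methyl 2-[(3S,6S)-6-hexadecyl-6-methoxy-3,6-dihydro-1,2-dioxin-3-yl]acetate | CCCCCCCCCCCCCCCC[C@@]1(OC)C=C[C@H](CC(=O)OC)OO1 | target

Total step count: 4. Longest linear sequence: 3 (5 → 7 → 8 → 12, or 1/2 → 4 → 8 → 12).

**Steps most likely to fail**

Step 2. Four things may go wrong. 1O2 may add [2+2] to the enamine, with C=C cleavage. The amine catalyst may be destroyed by photo-oxidation. Facial discrimination may be weak toward so small an electrophile. Renewed enamine formation may racemise C3 before capping. The fallback sets out from 5 and 4 and comes back at 12: the peroxide is brought in later as a racemate, and the enantiomers are parted by an enzyme. Wittig reaction of 5 with 4 (CH2Cl2, rt) gives methyl (4E)-6-oxodocos-4-enoate F1. Irradiation through Pyrex under O2 with tetraphenylporphyrin lets the enone photoenolise (E→Z isomerisation, then 1,5-H shift) to methyl (3E,5Z)-6-hydroxydocosa-3,5-dienoate F2. 1O2 traps this dienol by [4+2] cycloaddition as the racemic dioxinol methyl 2-(6-hexadecyl-6-hydroxy-3,6-dihydro-1,2-dioxin-3-yl)acetate F3. TsOH/MeOH equilibration gives 12 together with its enantiomer, methyl 2-[(3R,6R)-6-hexadecyl-6-methoxy-3,6-dihydro-1,2-dioxin-3-yl]acetate F4. A lipase (hydrolase class, chosen by screening for the (3R)-ester; phosphate buffer/MTBE) hydrolyses F4 to 2-[(3R,6R)-6-hexadecyl-6-methoxy-3,6-dihydro-1,2-dioxin-3-yl]acetic acid F5. Washing with aqueous NaHCO3 removes F5 and leaves 12.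

Step 4. Four things may go wrong. Excited 10 may abstract the γ-hydrogen (photoenolisation), which would erase C3. Light may induce O–O homolysis. Acid may cause Hock-type cleavage of the allylic hydroperoxide. The energy gap between the C6 epimers may be too small. The fallback sets out from 7 (with 2) and comes back at 10: the Z geometry is built chemically, so no light is needed. Ohira–Bestmann homologation of 7 (dimethyl (1-diazo-2-oxopropyl)phosphonate, K2CO3, MeOH, 0 °C) gives methyl (3S)-3-[(2-methoxypropan-2-yl)peroxy]pent-4-ynoate F6. Acyl Sonogashira coupling with 2 (PdCl2(PPh3)2, CuI, Et3N, THF) gives methyl (3S)-3-[(2-methoxypropan-2-yl)peroxy]-6-oxodocos-4-ynoate F7. Lindlar semihydrogenation (Pd/CaCO3–Pb, quinoline, H2, EtOAc) gives methyl (3S,4Z)-3-[(2-methoxypropan-2-yl)peroxy]-6-oxodocos-4-enoate F8. p-TsOH·H2O/MeOH in the dark then releases 10, which goes on through 11 to 12 as in step 4.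

Step 3. The keto ylide may be sluggish. Kornblum–DeLaMare-type fragmentation of the α-peroxy aldehyde, β-elimination of the peroxide toward the ester, or epimerisation at C3 may then overtake olefination. The fallback sets out from 7 and comes back at 8: C4=C5 is made with a more reactive ylide, and the C6–C7 bond is made by cross-coupling. S-Ethyl (triphenylphosphoranylidene)thioacetate (CH2Cl2, 0 °C) converts 7 into methyl (3S,4E)-6-(ethylsulfanyl)-3-[(2-methoxypropan-2-yl)peroxy]-6-oxohex-4-enoate F9. Fukuyama coupling of F9 with hexadecylzinc iodide F10 (from 1-iodohexadecane and zinc dust; PdCl2(PPh3)2 cat., toluene/THF, rt) gives 8.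

**Further compounds**
F1 | step 2 | methyl (4E)-6-oxodocos-4-enoate | CCCCCCCCCCCCCCCCC(=O)/C=C/CCC(=O)OC
F2 | step 2 | methyl (3E,5Z)-6-hydroxydocosa-3,5-dienoate | CCCCCCCCCCCCCCCC/C(O)=C/C=C/CC(=O)OC
F3 | step 2 | racemic methyl 2-(6-hexadecyl-6-hydroxy-3,6-dihydro-1,2-dioxin-3-yl)acetate | CCCCCCCCCCCCCCCCC1(O)C=CC(CC(=O)OC)OO1
F4 | step 2 | methyl 2-[(3R,6R)-6-hexadecyl-6-methoxy-3,6-dihydro-1,2-dioxin-3-yl]acetate | CCCCCCCCCCCCCCCC[C@]1(OC)C=C[C@@H](CC(=O)OC)OO1
F5 | step 2 | 2-[(3R,6R)-6-hexadecyl-6-methoxy-3,6-dihydro-1,2-dioxin-3-yl]acetic acid | CCCCCCCCCCCCCCCC[C@]1(OC)C=C[C@@H](CC(=O)O)OO1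
F6 | step 4 | methyl (3S)-3-[(2-methoxypropan-2-yl)peroxy]pent-4-ynoate | C#C[C@H](CC(=O)OC)OOC(C)(C)OC
F7 | step 4 | methyl (3S)-3-[(2-methoxypropan-2-yl)peroxy]-6-oxodocos-4-ynoate | CCCCCCCCCCCCCCCCC(=O)C#C[C@H](CC(=O)OC)OOC(C)(C)OC
F8 | step 4 | methyl (3S,4Z)-3-[(2-methoxypropan-2-yl)peroxy]-6-oxodocos-4-enoate | CCCCCCCCCCCCCCCCC(=O)/C=C\[C@H](CC(=O)OC)OOC(C)(C)OC
F9 | step 3 | methyl (3S,4E)-6-(ethylsulfanyl)-3-[(2-methoxypropan-2-yl)peroxy]-6-oxohex-4-enoate | CCSC(=O)/C=C/[C@H](CC(=O)OC)OOC(C)(C)OC
F10 | step 3 | hexadecylzinc iodide | CCCCCCCCCCCCCCCC[Zn]I
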